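**A count.** A count of 1.11 turnovers stood in the grey run at 120 min, a turnover being one natural-log step down in [free monomer], and I wanted that count for the violet flask at 2.5 h.

| setting | violet | grey | flask |
|---|---|---|---|
| free monomer | 0.010 M | 0.0050 M | 0.010 M |
| pre-initiator | 2.2 mol% | 2.2 mol% | 2.2 mol% |
| remark | the very flask that is asked about, followed so far | run made earlier |  |
| time |  |  | 2.5 h |

| run | time / min | monomer in chains / % | free monomer / % |
|---|---|---|---|
| violet | 2.00 | 1 | 97 |
| violet | 6.00 | 2 | 93 |
| violet | 10.0 | 0 | 94 |
| violet | 15.0 | 0 | 88 |
| violet | 25.0 | 0 | 84 |
| violet | 30.0 | 0 | 77 |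
| grey | 8.00 | 1 | 93 |
| grey | 20.0 | 0 | 87 |
| grey | 40.0 | 1 | 73 |
| grey | 60.0 | 1 | 63 |
| grey | 80.0 | 4 | 52 |
| grey | 120 | 3 | 33 |

(standard deviation of a reading: 1.5 percentage points)

- average number of monomer units in a chain (chains begun, living or dead) at 2.5 h
- part of the free monomer that has reacted at 2.5 h

- the average divides the monomer in chains by the number of chains begun, living and dead together
- candidate steps: free monomer -> uncatalysed product; free monomer + living end -> monomer in chains + living end; pre-initiator -> initiator; free monomer + initiator -> living end + monomer in chains; initiator -> spent initiator
- the earlier runs do not show the number of chains; that part of a forecast is a guess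

**First estimate.** The grey run at 60.0 min gave 0.00770 min⁻¹, which I took as a pseudo-first-order constant, so the violet flask would pass 1.16 turnovers and 68.7% of its free monomer would react.

**The objection.** But the grey run then ran ahead of that constant: its last reading held 0.185 extra turnovers, a gap of 6.7 percentage points in free monomer against a scatter of 1.5 points, while monomer in chains read 4% and 3%.

**Better estimate.** I let the extra turnovers grow with the square of time and doubled them, since the violet flask held twice the free monomer at the same loading. This gave the onset time, the time by which the violet flask gains one extra turnover, 197 min, and so 1.73 turnovers and 82.3% reacted.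

**Remaining doubt.** The count left 77.6% in the violet run at 30.0 min, where 77% was read, but the extra there was 0.0232 turnovers, so the doubling stayed untested. The number of chains was not shown, so I left dp as a guess.

**The forecast.** The forecast gave 74% reacted and dp 4, holding that “the uncatalysed reaction dominates”; my conversion stood higher.

**The result.** The flask gave 82.2% reacted, or 1.73 turnovers, and dp 256.

    free monomer → uncatalysed product (k = 0.00779 min⁻¹)
    free monomer + living end → monomer in chains + living end, rate k2*[living end]*[free monomer] (k = 1010 M⁻¹ min⁻¹)
    pre-initiator → initiator (k = 0.00276 min⁻¹)
    free monomer + initiator → living end + monomer in chains (k = 0.369 M⁻¹ min⁻¹)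
    initiator → spent initiator (k = 5.94 × 10⁻⁴ min⁻¹)

**Earlier reading.** The same flask read at 1.0 h counts 0.554 turnovers by the onset time 197 min, hence 42.5% reacted, and it gave 40.9%. That flask held 36.8% as uncatalysed product and 4.09% as monomer in chains, and its chains averaged 158 units.

The runs are calculated for an exercise; noise was put on by code.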